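## The problem

The target 9 is the aryl ester between the phenol oxygen of methyl (E)-4-hydroxycinnamate and (3S)-3-acetoxybutanoic acid; the benzene ring is 1,2,4-trisubstituted, with the acrylate on C1, a prenyl group on C3 and the acyloxy group on C4. There is no ring to close and only one stereocentre, C3 of the butanoyl chain, which is remote from every other group, so nothing in the molecule can control it and it has to be brought in intact. The first difficulty is the bond from ring C3 to the prenyl CH2: a phenoxide is ambident, O-alkylation and double alkylation compete, and the free ortho-prenylphenol closes to a 2,2-dimethylchroman as soon as acid is present. The second is the aryl ester of a β-acyloxy acid: the aryloxide is a good leaving group and the α-CH2 is acidic, so bases and nucleophilic acylation catalysts open an E1cB path that expels acetate and leaves a crotonate; this bond should be made last and without base. Three different esters (methyl, acetyl, aryl) rule out any late hydrolytic adjustment, and the (E)-cinnamate must survive heat or light. Two features of the structure make the chosen key step possible. (a) The oxygen on C4 with CH2–CH=C(CH3)2 on the adjacent C3, C1 (para to oxygen) blocked by the acrylate and C5 equivalent to C3 once the prenyl group is removed, is the retron of an aromatic Claisen rearrangement of a 1,1-dimethylallyl ether. (b) The single CH2 (C2 of the butanoyl chain) between the ester carbonyl and the O-bearing stereocentre makes the acyl group the one-carbon homologue of O-acetyl lactic acid, that is, the adduct of a ketene whose CH was once a diazo carbon.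

## Retrosynthesis

**Ester and chain in one cut.** From 9 the obvious cut is the ester C–O bond alone. Cutting it together with the C2–C3 bond of the butanoyl chain (retro ketene addition, then retro-Wolff rearrangement) leads to phenol 7 and ketene 8, and from 8 to the diazoketone 6. The double cut has two advantages. The ketene is generated without base and adds the phenol without a coupling agent, which removes the E1cB problem. The stereocentre becomes the α-carbon of a lactic acid derivative, and the 1,2-shift proceeds with retention while the priority order O > chain carbon > CH3 stays the same, so an (S)-lactate gives the required (3S) ester. The forward reaction must generate 8 under neutral conditions and have it captured by a hindered phenol before it decays.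

**Ring C3–CH2 bond.** Phenol 7 is not isolated. Its bond from ring C3 to the prenyl CH2 is cut by a retro-[3,3] shift to the aryl 1,1-dimethylallyl ether 4. Unlike direct C-prenylation, this delivers the allyl group through the oxygen itself, so it can only arrive ortho. Ether 4 is a para-disubstituted benzene whose two ortho positions are equivalent, so there is no regiochemical question. The oxygen that carries the allyl group is then the nucleophile for 8. Since the Claisen step needs only heat and the Wolff step only light, both can be run in one flask. Step 4 then joins 4 and 6 directly to 9 and forms three bonds: ring C3–CH2, chain C2–C3 and O–C(=O).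

**Diazoketone.** 6 is cut between the ketone carbon and the diazo carbon to the commercial acid chloride 5 (O-acetyl lactic acid chloride, S) and a one-carbon diazo reagent. The forward step must avoid base, which would turn 5 into a ketene and racemise it.

**Branched ether.** The tertiary allylic ether 4 cannot be made from a prenyl electrophile, which reacts at its primary carbon. The O–C(CH3)2 bond is therefore cut to phenol 1 and the tertiary propargylic chloride 2, with the alkyne of 3 serving as a masked vinyl group (3 to 4 by semi-hydrogenation). Copper catalysis fixes attack at the tertiary carbon. Both 1 and 2 are catalogue compounds.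

## Roads not taken

Alternative 1: The most obvious plan cuts the ring–prenyl bond and the ester C–O bond separately. Forward, the sodium phenoxide of 1 is C-alkylated with prenyl bromide to give 7, which is then acylated with (3S)-3-acetoxybutanoyl chloride A2 and pyridine. The alkylation has no regiocontrol: O-alkylation to the prenyl ether A1, double alkylation and acid-induced ring closure onto the prenyl double bond all compete. The acylation passes through an acylpyridinium or ketene in the presence of base, the conditions under which a β-acetoxy acyl compound loses acetic acid. A2 needs its own two or three steps from a 3-hydroxybutanoate. The chosen plan is no longer and solves both problems by mechanism.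

Alternative 2: The benzene ring is built rather than bought. A 3-hydroxy-2-pyrone carrying the acrylate at C6, A3, undergoes Diels–Alder addition with 5-methylhex-4-en-1-yne A4 and loses carbon dioxide to give 7. The para oxygen/acrylate relationship is already available in commercial 1, whereas A3 would need several steps. Nothing in an unactivated terminal alkyne secures which of its carbons bonds to C3 of the pyrone. The acrylate double bond is a better dienophile than the alkyne. The ester and the stereocentre would still remain to be dealt with.

Alternative 3: The stereocentre is made rather than bought, by cutting the C3–H bond of the butanoyl chain. Forward, 7 is acetoacetylated with the acetylketene from 2,2,6-trimethyl-4H-1,3-dioxin-4-one to give the aryl acetoacetate A5, which is O-acetylated to the enol acetate A6 as an E/Z mixture. A stereoconvergent asymmetric hydrogenation with a cationic rhodium bisphosphine catalyst such as [Rh(cod)(Me-DuPhos)]BF4 would then turn both geometric isomers into the (S)-acetate. The catalyst would have to distinguish the enol ester from the cinnamate double bond, itself a β-aryl acrylate, and from the prenyl group. Convergence of the two enol ester isomers is not assured, and the route is two steps longer. The lactate route needs no such selectivity.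

Key step: step 4

Remark: 1, 2, 5 and (trimethylsilyl)diazomethane are taken as catalogue chemicals; 5 is the acid chloride of O-acetyl-L-lactic acid and has the (S) configuration.

## Steps

Step 1
Reactants: 1 methyl (2E)-3-(4-hydroxyphenyl)prop-2-enoate; 2 3-chloro-3-methylbut-1-yne
Product: 3 methyl (2E)-3-{4-[(2-methylbut-3-yn-2-yl)oxy]phenyl}prop-2-enoate
Conditions: CuCl2·2H2O (cat.), DBU, MeCN, 0 °C
Reagents that add atoms: none
Why: Copper-catalysed propargylic etherification: the copper acetylide of 2 ionises to a copper allenylidene, which the phenoxide of 1 attacks at the tertiary carbon; this is the standard entry to aryl 1,1-dimethylpropargyl ethers, works best with acidic phenols such as 1, and at 0 °C leaves the cinnamate untouched.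

Step 2
Reactants: 3 methyl (2E)-3-{4-[(2-methylbut-3-yn-2-yl)oxy]phenyl}prop-2-enoate
Product: 4 methyl (2E)-3-{4-[(2-methylbut-3-en-2-yl)oxy]phenyl}prop-2-enoate
Conditions: H2 (1 atm), Pd/CaCO3 poisoned with Pb(OAc)2 (Lindlar catalyst), quinoline, EtOAc, 20 °C, stopped after one equivalent of H2
Reagents that add atoms: none
Why: Lindlar semi-hydrogenation: the terminal alkyne binds the poisoned palladium far more strongly than the vinyl group formed or the conjugated 1,2-disubstituted cinnamate double bond; the same reduction is routine on dimethylpropargyl ethers of coumarins, which contain the same cinnamate unit.

Step 3
Reactants: 5 (2S)-2-acetoxypropanoyl chloride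
Product: 6 (2S)-4-diazo-3-oxobutan-2-yl acetate
Conditions: TMSCHN2 (excess), THF/MeCN, 0 °C to 20 °C, dark
Reagents that add atoms: (trimethylsilyl)diazomethane, C[Si](C)(C)C=[N+]=[N-]
Why: First stage of an Arndt–Eistert homologation: C-acylation of the diazoalkane, then loss of the silyl group to chloride, gives the diazomethyl ketone; no base is present, so 5 cannot form a ketene, and the (S) stereocentre is not touched.

Step 4
Reactants: 4 methyl (2E)-3-{4-[(2-methylbut-3-en-2-yl)oxy]phenyl}prop-2-enoate; 6 (2S)-4-diazo-3-oxobutan-2-yl acetate
Product: 9 methyl (2E)-3-[4-{[(3S)-3-acetoxybutanoyl]oxy}-3-(3-methylbut-2-en-1-yl)phenyl]prop-2-enoate (CNP0290147.1), via ortho-prenylphenol 7 (not isolated), via acetoxy ketene 8 (not isolated)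
Conditions: 4, degassed toluene, 130 °C, sealed tube; then 0 °C, 6 (1.5 equiv, added in portions), hv (405 nm LED)
Reagents that add atoms: none
Why: Heating 4 triggers an aromatic Claisen rearrangement ([3,3] shift through a six-membered chair transition state, then tautomerisation of the 6-prenylcyclohexa-2,4-dienone) to phenol 7; in the same solution at 0 °C, 405 nm light expels N2 from 6 in a Wolff rearrangement in which the CH(CH3)OAc group migrates from the carbonyl carbon to the diazo carbon, and ketene 8 adds the O–H of 7 to give 9. The closest known reaction types are the Claisen rearrangement of aryl 1,1-dimethylallyl ethers with acylation of the liberated phenol in the same pot (as when it is run in an acid anhydride) and the photochemical Arndt–Eistert reaction with a phenol as the trap. No ring is closed; the only cyclic array is the transition state of the [3,3] shift. No stereocentre is created: the existing one is the migrating carbon of the 1,2-shift, which moves with retention, so the (S) centre of 5 becomes C3 (S) of the butanoate. The regioselectivity of the C–C bond is secured by the substrate: the para position is blocked by the acrylate, the two ortho positions of 4 are equivalent, and the allyl inversion of the [3,3] shift turns the branched 1,1-dimethylallyl ether into the linear prenyl group. The chemoselectivity of the capture rests on 7 being the only protic nucleophile present and on slow generation of 8, which holds ketene dimerisation (second order in 8) behind capture (first order in 8), and the absence of base removes the E1cB route to a crotonate. The (E)-cinnamate absorbs below about 350 nm and is not excited at 405 nm, and acyclic diazomethyl ketones react from the s-Z conformer, which rearranges in concert with loss of N2, so O–H insertion of a free carbene should be minor.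

## Compound list

1 | methyl (2E)-3-(4-hydroxyphenyl)prop-2-enoate | COC(=O)/C=C/c1ccc(O)cc1 | starting material
2 | 3-chloro-3-methylbut-1-yne | CC(C)(Cl)C#C | starting material
3 | methyl (2E)-3-{4-[(2-methylbut-3-yn-2-yl)oxy]phenyl}prop-2-enoate | COC(=O)/C=C/c1ccc(OC(C)(C)C#C)cc1 | intermediate
4 | methyl (2E)-3-{4-[(2-methylbut-3-en-2-yl)oxy]phenyl}prop-2-enoate | COC(=O)/C=C/c1ccc(OC(C)(C)C=C)cc1 | intermediate
5 | (2S)-2-acetoxypropanoyl chloride | C[C@H](OC(C)=O)C(Cl)=O | starting material
6 | (2S)-4-diazo-3-oxobutan-2-yl acetate | C[C@H](OC(C)=O)C(=O)C=[N+]=[N-] | intermediate
7 | methyl (2E)-3-[4-hydroxy-3-(3-methylbut-2-en-1-yl)phenyl]prop-2-enoate (formed and consumed in step 4) | COC(=O)/C=C/c1ccc(O)c(CC=C(C)C)c1 | intermediate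
8 | (2S)-4-oxobut-3-en-2-yl acetate, a ketene (formed and consumed in step 4) | C[C@H](OC(C)=O)C=C=O | intermediate
9 | methyl (2E)-3-[4-{[(3S)-3-acetoxybutanoyl]oxy}-3-(3-methylbut-2-en-1-yl)phenyl]prop-2-enoate | COC(=O)/C=C/c1ccc(OC(=O)C[C@H](C)OC(C)=O)c(CC=C(C)C)c1 | target

## Step count and least certain steps

Total step count: 4. Longest linear sequence: 3 (steps 1, 2 and 4); step 3 is a one-step branch that enters in step 4.

**Step 4 (key step).** The most likely failure is loss of the β-acetoxy group at the ketene stage. This could happen by an intramolecular 1,3-acyl shift of the acetate onto the ketene carbon, or by elimination from the enol formed on addition. Either would compete with a slow, uncatalysed capture by a hindered and fairly acidic phenol; ketene dimerisation is the second concern. As fallback, only the thermal stage is run and phenol 7 is isolated. It is then esterified with (3S)-3-acetoxybutanoic acid F1, made by acetylation of commercial (S)-3-hydroxybutanoic acid (Ac2O, pyridine), under carbodiimide activation (EDC·HCl, catalytic DMAP, CH2Cl2, 0 °C). This fallback sets out from 7 and comes back at 9. It gives up the lactate homologation but keeps the Claisen solution to the prenyl problem.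

**Step 3.** The most likely failure is protonation of the diazo carbon by hydrogen chloride, followed by chloride substitution, if desilylation lags. Incomplete acylation of the weakly nucleophilic silyl diazoalkane is the other risk. The fallback is a diazoalkane-free route in which the one-carbon unit is an isocyanide carbon. Addition of 5 to (isocyanoimino)triphenylphosphorane in CH2Cl2 and aqueous work-up, with loss of triphenylphosphine oxide, gives the α-keto hydrazonoyl chloride (2S)-4-chloro-4-hydrazinylidene-3-oxobutan-2-yl acetate F2. Triethylamine then dehydrochlorinates F2 to the diazoketone. This fallback sets out from 5 and comes back at 6.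

**Step 2.** The most likely failure is over-reduction of the new vinyl group, and to a lesser extent of the cinnamate double bond, once the alkyne is consumed. The fallback avoids the alkyne altogether. Phenol 1 undergoes palladium-catalysed decarboxylative allylic etherification with tert-butyl 2-methylbut-3-en-2-yl carbonate F3 (from 2-methylbut-3-en-2-ol, n-BuLi and Boc2O), using Pd(PPh3)4 (zerovalent palladium) in THF at 0 °C. The phenoxide attacks the more substituted end of the 1,1-dimethylallyl palladium cation and gives the branched ether directly. This fallback sets out from 1 and comes back at 4, replacing steps 1 and 2.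

## Further compounds

F1 | step 4 | (3S)-3-acetoxybutanoic acid | C[C@H](OC(C)=O)CC(=O)O
F2 | step 3 | (2S)-4-chloro-4-hydrazinylidene-3-oxobutan-2-yl acetate | C[C@H](OC(C)=O)C(=O)C(Cl)=NN
F3 | step 2 | tert-butyl 2-methylbut-3-en-2-yl carbonate | CC(C)(C)OC(=O)OC(C)(C)C=C
A1 | alternative 1 | methyl (2E)-3-{4-[(3-methylbut-2-en-1-yl)oxy]phenyl}prop-2-enoate | COC(=O)/C=C/c1ccc(OCC=C(C)C)cc1
A2 | alternative 1 | (3S)-3-acetoxybutanoyl chloride | C[C@H](OC(C)=O)CC(Cl)=O
A3 | alternative 2 | methyl (2E)-3-(5-hydroxy-6-oxo-6H-pyran-2-yl)prop-2-enoate | COC(=O)/C=C/c1ccc(O)c(=O)o1
A4 | alternative 2 | 5-methylhex-4-en-1-yne | C#CCC=C(C)C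
A5 | alternative 3 | methyl (2E)-3-[3-(3-methylbut-2-en-1-yl)-4-(3-oxobutanoyloxy)phenyl]prop-2-enoate | COC(=O)/C=C/c1ccc(OC(=O)CC(C)=O)c(CC=C(C)C)c1
A6 | alternative 3 | methyl (2E)-3-[4-(3-acetoxybut-2-enoyloxy)-3-(3-methylbut-2-en-1-yl)phenyl]prop-2-enoate (E/Z mixture at the enol acetate) | COC(=O)/C=C/c1ccc(OC(=O)C=C(C)OC(C)=O)c(CC=C(C)C)c1
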